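## Plan

- **Cuts:** C12–C13 (ring closure), then C3–C4 (union of fragments A and B), N–C1, C6–C7, C8=C9, C10–C11 and C14–C15.
- **Enabling feature:** the C12 carbinol sits between the unsubstituted C13 methylene and the methoxy-bearing C11. C13 can therefore be a primary carbon nucleophile released from a carboxylic acid one carbon longer. C12 can be an α-methoxy aldehyde whose C11–O dipole steers attack to 11,12-anti. The flat arene–anilide–(2E,4Z)-dienamide and the E-C8=C9 alkene stiffen the seco chain of the 19-membered ansa ring.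
- **Forward order:** fragment A (arene, C13–C15, C1–C3) and fragment B (C4–C12, carbamate already in place) are joined at C3–C4. Z-semi-reduction and activation follow, then the decarboxylative chromium ring closure, which makes the only new ring. The aryl dimethyl ether is then taken to the quinone and the hydroquinone.
- **Stereochemistry:** C14/C15 and C10/C11 come from one and the same (Z)-crotyldiisopinocampheylborane. C6/C7 come from but-3-yn-2-ol through an allenylstannane. C12 is set by C11 during ring closure. E-C2=C3 comes from the iodoacrylic acid, Z-C4=C5 from the semi-reduction, and E-C8=C9 from cross-metathesis.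
- **Helpers:** the extra carboxyl carbon and the phthalimide leave in the key step itself. The silyl group at O12 leaves in step 20 and the aryl methyl ethers in step 23.

Key step: step 22

Remark: positions follow the benzenoid ansamycin numbering. C1 is the amide carbonyl, C2–C15 run along the ansa chain to the benzylic carbon, and C16–C21 are the arene (C16 bears C15, C18 and C21 bear oxygen, C20 bears nitrogen). The hydroquinone target is assumed to be air-sensitive and is handled under argon.

## Route

Step 1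
Reactants: 1 2-hydroxy-5-methoxy-3-nitrobenzaldehyde
Product: 2 2,5-dimethoxy-3-nitrobenzaldehyde
Conditions: MeI, K2CO3, DMF, rt to 40 °C
Reagents that add atoms: iodomethane CI
Why: Williamson O-methylation of the acidic ortho-nitrophenol should leave the aldehyde and the nitro group untouched.

Step 2
Reactants: 2 2,5-dimethoxy-3-nitrobenzaldehyde
Product: 4 (1R,2S)-1-(2,5-dimethoxy-3-nitrophenyl)-2-methylbut-3-en-1-ol, via diisopinocampheylborinate 3 (not isolated)
Conditions: cis-2-butene, n-BuLi, KOt-Bu, THF, −78 to −45 °C; (+)-Ipc2BOMe, −78 °C; BF3·OEt2; 2, −78 °C; then NaOH, H2O2, 0 °C to rt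
Reagents that add atoms: (Z)-crotyldiisopinocampheylborane from (−)-α-pinene C/C=C\CB([C@H]1C[C@H]2C[C@@H]([C@@H]1C)C2(C)C)[C@H]1C[C@H]2C[C@@H]([C@@H]1C)C2(C)C
Why: In the Brown asymmetric crotylboration the chair Zimmerman–Traxler transition state turns the Z-crotyl geometry into the 14,15-syn relation, and the isopinocampheyl groups select the aldehyde face that gives 15R,14S.

Step 3
Reactants: 4 (1R,2S)-1-(2,5-dimethoxy-3-nitrophenyl)-2-methylbut-3-en-1-ol
Product: 5 2,5-dimethoxy-1-[(1R,2S)-1-methoxy-2-methylbut-3-en-1-yl]-3-nitrobenzene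
Conditions: NaH, MeI, THF/DMF, 0 °C
Reagents that add atoms: iodomethane CI
Why: Williamson etherification of the benzylic alkoxide installs the C15 methoxy group without touching a stereocentre.

Step 4
Reactants: 5 2,5-dimethoxy-1-[(1R,2S)-1-methoxy-2-methylbut-3-en-1-yl]-3-nitrobenzene
Product: 7 (3S,4R)-4-(2,5-dimethoxy-3-nitrophenyl)-4-methoxy-3-methylbutan-1-ol, via B-alkyl-9-borabicyclononane 6 (not isolated)
Conditions: 9-BBN, THF, 0 °C to rt; then NaOH, H2O2, 0 °C
Reagents that add atoms: hydrogen peroxide OO; 9-borabicyclo[3.3.1]nonane B1C2CCCC1CCC2 (boron in 6 only)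
Why: Anti-Markovnikov hydroboration–oxidation of the monosubstituted alkene with a dialkylborane that tolerates the nitro group should give the primary alcohol.

Step 5
Reactants: 7 (3S,4R)-4-(2,5-dimethoxy-3-nitrophenyl)-4-methoxy-3-methylbutan-1-ol
Product: 8 (3S,4R)-4-(2,5-dimethoxy-3-nitrophenyl)-4-methoxy-3-methylbutanoic acid
Conditions: TEMPO (cat.), PhI(OAc)2, MeCN/H2O, rt
Reagents that add atoms: water O
Why: Oxoammonium oxidation (TEMPO/PhI(OAc)2) runs through the aldehyde hydrate to the acid, whose carboxyl carbon is the later leaving carbon on C13.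

Step 6
Reactants: 8 (3S,4R)-4-(2,5-dimethoxy-3-nitrophenyl)-4-methoxy-3-methylbutanoic acid
Product: 9 (3S,4R)-4-(3-amino-2,5-dimethoxyphenyl)-4-methoxy-3-methylbutanoic acid
Conditions: H2 (1 atm), Pt/C, EtOAc, rt
Reagents that add atoms: none
Why: Catalytic hydrogenation of the nitroarene over platinum is chosen because platinum is a poor hydrogenolysis catalyst, so the benzylic methyl ether should survive.

Step 7
Reactants: 10 diethyl 2-methylmalonate
Product: 11 diethyl 2-(diiodomethyl)-2-methylmalonate
Conditions: NaH, CHI3, Et2O, reflux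
Reagents that add atoms: iodoform IC(I)I
Why: C-alkylation of the malonate enolate with iodoform should give the diiodomethyl malonate.

Step 8
Reactants: 11 diethyl 2-(diiodomethyl)-2-methylmalonate
Product: 12 (E)-3-iodo-2-methylprop-2-enoic acid
Conditions: KOH, EtOH/H2O, reflux; then HCl
Reagents that add atoms: potassium hydroxide [K+].[OH-] (oxygen of the carboxyl group)
Why: Saponification followed by decarboxylative elimination of iodide should deliver the more stable E-iodoacrylic acid, which fixes the C2=C3 geometry.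

Step 9
Reactants: 12 (E)-3-iodo-2-methylprop-2-enoic acid; 9 (3S,4R)-4-(3-amino-2,5-dimethoxyphenyl)-4-methoxy-3-methylbutanoic acid
Product: 14 fragment A (3S,4R)-4-{3-[(E)-3-iodo-2-methylprop-2-enamido]-2,5-dimethoxyphenyl}-4-methoxy-3-methylbutanoic acid, via iodoacryloyl chloride 13 (not isolated)
Conditions: 12, (COCl)2, DMF (cat.), CH2Cl2, 0 °C to rt, concentrate; then 9, NaHCO3, THF/H2O, 0 °C; acidify to pH 3
Reagents that add atoms: oxalyl chloride ClC(=O)C(=O)Cl (chlorine in 13 only)
Why: Schotten–Baumann N-acylation of an amino acid should be selective because the carboxylate stays masked as its salt while the aniline takes the preformed acid chloride.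

Step 10
Reactants: 15 (tert-butyldimethylsilyloxy)acetaldehyde
Product: 17 (2R,3S)-1-(tert-butyldimethylsilyloxy)-3-methylpent-4-en-2-ol, via diisopinocampheylborinate 16 (not isolated)
Conditions: cis-2-butene, n-BuLi, KOt-Bu, THF, −78 to −45 °C; (+)-Ipc2BOMe, −78 °C; BF3·OEt2; 15, −78 °C; then NaOH, H2O2, 0 °C
Reagents that add atoms: (Z)-crotyldiisopinocampheylborane from (−)-α-pinene C/C=C\CB([C@H]1C[C@H]2C[C@@H]([C@@H]1C)C2(C)C)[C@H]1C[C@H]2C[C@@H]([C@@H]1C)C2(C)C
Why: The same Brown crotylboration reagent as in step 2 sets the 10,11-syn pair (11R,10S) through the same chair transition state and the same facial preference.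

Step 11
Reactants: 17 (2R,3S)-1-(tert-butyldimethylsilyloxy)-3-methylpent-4-en-2-ol
Product: 18 tert-butyl{[(2R,3S)-2-methoxy-3-methylpent-4-en-1-yl]oxy}dimethylsilane
Conditions: Me3OBF4, 1,8-bis(dimethylamino)naphthalene, 4 Å MS, CH2Cl2, rt
Reagents that add atoms: trimethyloxonium tetrafluoroborate C[O+](C)C.F[B-](F)(F)F
Why: Meerwein-salt methylation forms no alkoxide, so migration of the silyl group from O12 to O11 is avoided.

Step 12
Reactants: 18 tert-butyl{[(2R,3S)-2-methoxy-3-methylpent-4-en-1-yl]oxy}dimethylsilane; 19 methacrolein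
Product: 20 (2E,4S,5R)-6-(tert-butyldimethylsilyloxy)-5-methoxy-2,4-dimethylhex-2-enal
Conditions: second-generation Hoveyda–Grubbs catalyst (5 mol %), 19 (excess), CH2Cl2, 40 °C
Reagents that add atoms: none
Why: Olefin cross-metathesis of a terminal alkene with methacrolein should give the trisubstituted enal with the thermodynamically preferred E-C8=C9 geometry in one operation.

Step 13
Reactants: 21 but-3-yn-2-ol (one enantiomer)
Product: 22 but-3-yn-2-yl methanesulfonate
Conditions: MsCl, Et3N, CH2Cl2, −78 to 0 °C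
Reagents that add atoms: methanesulfonyl chloride CS(=O)(=O)Cl
Why: O-Sulfonylation does not touch the C–O bond, so the configuration is kept.

Step 14
Reactants: 22 but-3-yn-2-yl methanesulfonate
Product: 23 tributyl(buta-1,2-dien-1-yl)stannane
Conditions: Bu3SnH, LDA, THF, 0 °C; CuBr·SMe2, −78 °C; then 22, −78 °C
Reagents that add atoms: tributylstannyllithium [Li][Sn](CCCC)(CCCC)CCCC
Why: Anti-SN2' displacement of the propargylic mesylate by the stannylcuprate should transfer the central chirality of 22 into the axial chirality of the allene.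

Step 15
Reactants: 20 (2E,4S,5R)-6-(tert-butyldimethylsilyloxy)-5-methoxy-2,4-dimethylhex-2-enal; 23 tributyl(buta-1,2-dien-1-yl)stannane (enantiomer chosen to give 24)
Product: 24 (3S,4R,5E,7S,8R)-9-(tert-butyldimethylsilyloxy)-8-methoxy-3,5,7-trimethylnon-5-en-1-yn-4-ol
Conditions: BF3·OEt2, CH2Cl2, −78 °C; aq. NaHCO3
Reagents that add atoms: none
Why: In the Lewis-acid-promoted SE2' addition of a chiral allenylstannane, C–C bond formation anti to tin sets C6 (S with the chosen enantiomer), and the open antiperiplanar transition state should give the 6,7-syn adduct (7R) under reagent control.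

Step 16
Reactants: 24 (3S,4R,5E,7S,8R)-9-(tert-butyldimethylsilyloxy)-8-methoxy-3,5,7-trimethylnon-5-en-1-yn-4-ol
Product: 26 fragment B (3S,4R,5E,7S,8R)-9-(tert-butyldimethylsilyloxy)-8-methoxy-3,5,7-trimethylnon-5-en-1-yn-4-yl carbamate, via N-trichloroacetyl carbamate 25 (not isolated)
Conditions: Cl3CC(O)NCO, CH2Cl2, 0 °C; then K2CO3 (cat.), MeOH, rt
Reagents that add atoms: trichloroacetyl isocyanate O=C=NC(=O)C(Cl)(Cl)Cl
Why: Carbamoylation with an acyl isocyanate and methanolysis of the activating acyl group places the C7 carbamate now, so O7 needs no protecting group and the later free O12–H needs no differentiation.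

Step 17
Reactants: 26 fragment B carbamate; 14 fragment A iodoacrylanilide acid
Product: 27 (2E)-2-en-4-ynamide seco acid (C3–C4 joined, O12 silylated)
Conditions: PdCl2(PPh3)2 (5 mol %), CuI (10 mol %), Et3N, degassed THF, rt
Reagents that add atoms: none
Why: Sonogashira coupling of the activated β-iodoacrylamide with the terminal alkyne keeps the E-C2=C3 geometry and tolerates the carboxylate, the carbamate and the anilide.

Step 18
Reactants: 27 (2E)-2-en-4-ynamide seco acid
Product: 28 (2E,4Z)-dienamide seco acid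
Conditions: Zn dust activated with Cu(OAc)2 and AgNO3, MeOH/H2O, rt to 40 °C, dark
Reagents that add atoms: none
Why: Boland-type semi-reduction delivers both hydrogens to one face of a conjugated alkyne, so it should give the Z-C4=C5 alkene without touching isolated or already conjugated C=C bonds.

Step 19
Reactants: 28 (2E,4Z)-dienamide seco acid
Product: 29 N-hydroxyphthalimide ester of 28
Conditions: N-hydroxyphthalimide, DIC, DMAP (cat.), CH2Cl2, rt
Reagents that add atoms: N-hydroxyphthalimide ON1C(=O)c2ccccc2C1=O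
Why: Carbodiimide (Steglich-type) esterification turns the only carboxylic acid into the redox-active ester.

Step 20
Reactants: 29 N-hydroxyphthalimide ester of 28
Product: 30 C12 primary alcohol
Conditions: HF (48 % aq.), MeCN, 0 °C
Reagents that add atoms: none
Why: Mildly acidic fluoride desilylation of a primary silyl ether should spare the base-labile active ester, the allylic carbamate and the benzylic ether.

Step 21
Reactants: 30 C12 primary alcohol
Product: 31 C12 aldehyde redox-active ester (cyclisation precursor)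
Conditions: TEMPO (cat.), PhI(OAc)2, CH2Cl2, rt; used directly
Reagents that add atoms: none
Why: Anhydrous oxoammonium oxidation stops at the aldehyde under slightly acidic conditions that should neither epimerise C11 nor attack the electron-rich anilide.

Step 22
Reactants: 31 C12 aldehyde redox-active ester
Product: 33 18,21-di-O-methyl macrocycle (19-membered ansa lactam with free 12S hydroxyl), via alkylchromium dichloride 32 (not isolated)
Conditions: CrCl2 (10 equiv), DMF/THF, rt; 31 added by syringe pump over 12 h (final 2 mM); aq. potassium sodium tartrate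
Reagents that add atoms: chromium dichloride Cl[Cr]Cl (chromium and chlorine in 32 only)
Why: Proposed new method: CrCl2 transfers one electron to the N-acyloxyphthalimide of 31, N–O cleavage and loss of CO2 release the primary C13 radical, and a second divalent chromium captures it faster than it can abstract hydrogen or add to the diene, giving the trivalent alkylchromium 32, which adds to the chromium-bound C12 aldehyde. The closest known reaction types are the intermolecular decarboxylative alkyl Nozaki–Hiyama–Kishi addition of redox-active esters to aldehydes and the ring-closing Nozaki–Hiyama–Kishi reaction of alkenyl iodides; what is new is the ring-closing use of a carboxylate-derived sp3 nucleophile. The single ring closes in a 19-exo-trig mode, with C13 attacking the carbonyl carbon C12 while the C=O bond stays outside the ring. C12 is controlled by C11: solvated trivalent chromium should not chelate the methoxy group, so the polar Felkin–Anh (Cornforth) arrangement applies, and attack anti to the C11–O bond past the C11 hydrogen should give the 11,12-anti (12S) alcohol. The step needs chemoselectivity for the aldehyde over the anilide and carbamate N–H, the dienamide and the aryl ethers, which the low basicity and high oxophilicity of alkylchromium reagents secure; it also needs ring closure to win over oligomerisation, which slow addition into a large excess of concentrated CrCl2 secures, helped by the rigid anilide–dienamide and E-C8=C9 segments. The free C12 hydroxyl emerges as it stands in the target, so no protecting group is spent on it.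

Step 23
Reactants: 33 18,21-di-O-methyl macrocycle
Product: 34 18,21-benzoquinone macrocycle
Conditions: (NH4)2Ce(NO3)6, MeCN/H2O, −10 to 0 °C
Reagents that add atoms: water O
Why: Oxidative demethylation of a 1,4-dimethoxyarene by tetravalent cerium is fast at low temperature and is the standard way to unmask ansamycin quinones in the presence of dienamide, carbamate and secondary alcohol.

Step 24
Reactants: 34 18,21-benzoquinone macrocycle
Product: 35 target CNP0548031.1 (18,21-hydroquinone)
Conditions: Na2S2O4, EtOAc/H2O, rt, argon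
Reagents that add atoms: none
Why: Dithionite reduction of a quinone to its hydroquinone is chemoselective and touches no stereocentre or alkene.

## Compound list

1 | 2-hydroxy-5-methoxy-3-nitrobenzaldehyde | COc1cc(C=O)c(O)c([N+](=O)[O-])c1 | starting material
2 | 2,5-dimethoxy-3-nitrobenzaldehyde | COc1cc(C=O)c(OC)c([N+](=O)[O-])c1 | intermediate
3 | diisopinocampheylborinate of 4 | COc1cc([C@H](OB([C@H]2C[C@H]3C[C@@H]([C@@H]2C)C3(C)C)[C@H]2C[C@H]3C[C@@H]([C@@H]2C)C3(C)C)[C@@H](C)C=C)c(OC)c([N+](=O)[O-])c1 | intermediate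
4 | (1R,2S)-1-(2,5-dimethoxy-3-nitrophenyl)-2-methylbut-3-en-1-ol | COc1cc([C@H](O)[C@@H](C)C=C)c(OC)c([N+](=O)[O-])c1 | intermediate
5 | 2,5-dimethoxy-1-[(1R,2S)-1-methoxy-2-methylbut-3-en-1-yl]-3-nitrobenzene | COc1cc([C@H](OC)[C@@H](C)C=C)c(OC)c([N+](=O)[O-])c1 | intermediate
6 | B-alkyl-9-borabicyclononane adduct of 5 | COc1cc([C@H](OC)[C@@H](C)CCB2C3CCCC2CCC3)c(OC)c([N+](=O)[O-])c1 | intermediate
7 | (3S,4R)-4-(2,5-dimethoxy-3-nitrophenyl)-4-methoxy-3-methylbutan-1-ol | COc1cc([C@H](OC)[C@@H](C)CCO)c(OC)c([N+](=O)[O-])c1 | intermediate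
8 | (3S,4R)-4-(2,5-dimethoxy-3-nitrophenyl)-4-methoxy-3-methylbutanoic acid | COc1cc([C@H](OC)[C@@H](C)CC(=O)O)c(OC)c([N+](=O)[O-])c1 | intermediate
9 | (3S,4R)-4-(3-amino-2,5-dimethoxyphenyl)-4-methoxy-3-methylbutanoic acid | COc1cc([C@H](OC)[C@@H](C)CC(=O)O)c(OC)c(N)c1 | intermediate
10 | diethyl 2-methylmalonate | CCOC(=O)C(C)C(=O)OCC | starting material
11 | diethyl 2-(diiodomethyl)-2-methylmalonate | CCOC(=O)C(C)(C(I)I)C(=O)OCC | intermediate
12 | (E)-3-iodo-2-methylprop-2-enoic acid | OC(=O)/C(C)=C/I | intermediate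
13 | (E)-3-iodo-2-methylprop-2-enoyl chloride | ClC(=O)/C(C)=C/I | intermediate
14 | fragment A, (3S,4R)-4-{3-[(E)-3-iodo-2-methylprop-2-enamido]-2,5-dimethoxyphenyl}-4-methoxy-3-methylbutanoic acid | COc1cc([C@H](OC)[C@@H](C)CC(=O)O)c(OC)c(NC(=O)/C(C)=C/I)c1 | intermediate
15 | (tert-butyldimethylsilyloxy)acetaldehyde | CC(C)(C)[Si](C)(C)OCC=O | starting material
16 | diisopinocampheylborinate of 17 | B(O[C@@H](CO[Si](C)(C)C(C)(C)C)[C@@H](C)C=C)([C@H]1C[C@H]2C[C@@H]([C@@H]1C)C2(C)C)[C@H]1C[C@H]2C[C@@H]([C@@H]1C)C2(C)C | intermediate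
17 | (2R,3S)-1-(tert-butyldimethylsilyloxy)-3-methylpent-4-en-2-ol | O[C@@H](CO[Si](C)(C)C(C)(C)C)[C@@H](C)C=C | intermediate
18 | tert-butyl{[(2R,3S)-2-methoxy-3-methylpent-4-en-1-yl]oxy}dimethylsilane | CO[C@@H](CO[Si](C)(C)C(C)(C)C)[C@@H](C)C=C | intermediate
19 | methacrolein | CC(=C)C=O | starting material
20 | (2E,4S,5R)-6-(tert-butyldimethylsilyloxy)-5-methoxy-2,4-dimethylhex-2-enal | CO[C@@H](CO[Si](C)(C)C(C)(C)C)[C@@H](C)/C=C(\C)C=O | intermediate
21 | but-3-yn-2-ol (one enantiomer; configuration of 21–23 left unspecified in the SMILES) | CC(O)C#C | starting material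
22 | but-3-yn-2-yl methanesulfonate | CC(OS(C)(=O)=O)C#C | intermediate
23 | tributyl(buta-1,2-dien-1-yl)stannane | CC([H])=C=C([H])[Sn](CCCC)(CCCC)CCCC | intermediate
24 | (3S,4R,5E,7S,8R)-9-(tert-butyldimethylsilyloxy)-8-methoxy-3,5,7-trimethylnon-5-en-1-yn-4-ol | CO[C@@H](CO[Si](C)(C)C(C)(C)C)[C@@H](C)/C=C(\C)[C@H](O)[C@@H](C)C#C | intermediate
25 | N-trichloroacetyl carbamate of 24 | CO[C@@H](CO[Si](C)(C)C(C)(C)C)[C@@H](C)/C=C(\C)[C@H](OC(=O)NC(=O)C(Cl)(Cl)Cl)[C@@H](C)C#C | intermediate
26 | fragment B, C7 carbamate of 24 | CO[C@@H](CO[Si](C)(C)C(C)(C)C)[C@@H](C)/C=C(\C)[C@H](OC(N)=O)[C@@H](C)C#C | intermediate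
27 | (2E)-2-en-4-ynamide seco acid | CO[C@@H](CO[Si](C)(C)C(C)(C)C)[C@@H](C)/C=C(\C)[C@H](OC(N)=O)[C@@H](C)C#C/C=C(\C)C(=O)Nc1cc(OC)cc([C@H](OC)[C@@H](C)CC(=O)O)c1OC | intermediate
28 | (2E,4Z)-dienamide seco acid | CO[C@@H](CO[Si](C)(C)C(C)(C)C)[C@@H](C)/C=C(\C)[C@H](OC(N)=O)[C@@H](C)/C=C\C=C(/C)C(=O)Nc1cc(OC)cc([C@H](OC)[C@@H](C)CC(=O)O)c1OC | intermediate
29 | N-hydroxyphthalimide ester of 28 | CO[C@@H](CO[Si](C)(C)C(C)(C)C)[C@@H](C)/C=C(\C)[C@H](OC(N)=O)[C@@H](C)/C=C\C=C(/C)C(=O)Nc1cc(OC)cc([C@H](OC)[C@@H](C)CC(=O)ON2C(=O)c3ccccc3C2=O)c1OC | intermediate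
30 | C12 primary alcohol, redox-active ester | CO[C@@H](CO)[C@@H](C)/C=C(\C)[C@H](OC(N)=O)[C@@H](C)/C=C\C=C(/C)C(=O)Nc1cc(OC)cc([C@H](OC)[C@@H](C)CC(=O)ON2C(=O)c3ccccc3C2=O)c1OC | intermediate
31 | C12 aldehyde, redox-active ester | CO[C@@H](C=O)[C@@H](C)/C=C(\C)[C@H](OC(N)=O)[C@@H](C)/C=C\C=C(/C)C(=O)Nc1cc(OC)cc([C@H](OC)[C@@H](C)CC(=O)ON2C(=O)c3ccccc3C2=O)c1OC | intermediate
32 | C13 alkylchromium dichloride bearing the C12 aldehyde | CO[C@@H](C=O)[C@@H](C)/C=C(\C)[C@H](OC(N)=O)[C@@H](C)/C=C\C=C(/C)C(=O)Nc1cc(OC)cc([C@H](OC)[C@@H](C)C[Cr](Cl)Cl)c1OC | intermediate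
33 | 18,21-di-O-methyl macrocycle | CO[C@@H]1[C@@H](C)/C=C(\C)[C@H](OC(N)=O)[C@@H](C)/C=C\C=C(/C)C(=O)Nc2cc(OC)cc(c2OC)[C@H](OC)[C@@H](C)C[C@@H]1O | intermediate
34 | 18,21-benzoquinone macrocycle | CO[C@@H]1[C@@H](C)/C=C(\C)[C@H](OC(N)=O)[C@@H](C)/C=C\C=C(/C)C(=O)NC2=CC(=O)C=C(C2=O)[C@H](OC)[C@@H](C)C[C@@H]1O | intermediate
35 | CNP0548031.1 | CO[C@@H]1[C@@H](C)/C=C(\C)[C@H](OC(N)=O)[C@@H](C)/C=C\C=C(/C)C(=O)Nc2cc(O)cc(c2O)[C@H](OC)[C@@H](C)C[C@@H]1O | target

## Step count

Total step count: 24. Longest linear sequence: 15 (steps 1–6, 9, 17–24).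

## Steps most likely to fail

**1. Step 22.** Oligomerisation may outrun ring closure. The C13 radical or the alkylchromium may be quenched to a methyl group before it reaches C12. Facial selectivity at C12 may also be poor inside the forming ring.

The fallback reverses the order of the two unions, sets out from 26 and 14, and uses known reaction types only.
- Desilylation of 26 (HF, MeCN) gives the alkynyl C12 alcohol F1.
- TEMPO/PhI(OAc)2 oxidation gives the alkynyl C12 aldehyde F2.
- In parallel, 14 is esterified with N-hydroxyphthalimide and DIC to the iodoacrylanilide redox-active ester F3.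
- The intermolecular decarboxylative chromium addition of F3 to F2 (nickel-free CrCl2, so that the alkenyl iodide stays inert) gives, under the same Felkin–Anh control, the open-chain 12S alcohol F4.
- Intramolecular Sonogashira coupling at high dilution (PdCl2(PPh3)2, CuI, Et3N) closes the ring at C3–C4 to the macrocyclic enyne F5.
- Semi-reduction with Zn, Cu(OAc)2 and AgNO3 comes back to the route at 33.

**2. Step 15.** The sp2-branched enal may show eroded syn selectivity in the open transition state. The Lewis acid may also ionise the allylic alcohol as it forms.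

The fallback sets out from 20 and builds C6/C7 by auxiliary control.
- An Evans syn aldol with (R)-4-benzyl-3-propionyloxazolidin-2-one (Bu2BOTf, Et3N) gives the syn aldol imide F6.
- Transamidation (MeONHMe·HCl, AlMe3) gives the Weinreb amide F7.
- TESOTf and 2,6-lutidine give the O7 triethylsilyl ether F8.
- i-Bu2AlH at −78 °C gives the C5 aldehyde F9.
- Ohira–Bestmann homologation (K2CO3, MeOH) gives the silylated alkyne F10.
- Selective removal of the secondary triethylsilyl group (PPTS, MeOH, 0 °C) comes back to the route at 24.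

**3. Step 18.** Over-reduction, stalling on the polyfunctional zinc carboxylate, or Z-to-E isomerisation of the new alkene may occur.

The fallback sets the Z geometry before the union, sets out from 26 and 14, and replaces steps 17 and 18.
- Rhodium-catalysed trans-hydroboration of the terminal alkyne of 26 ([Rh(cod)Cl]2, P(i-Pr)3, Et3N, pinacolborane) gives the (Z)-alkenyl pinacolboronate F11.
- Suzuki–Miyaura coupling with 14 (PdCl2(dppf), K3PO4, DMF/H2O, rt) proceeds with retention at both alkenes and comes back to the route at 28.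

## Further compounds

F1 | step 22 | alkynyl C12 alcohol | CO[C@@H](CO)[C@@H](C)/C=C(\C)[C@H](OC(N)=O)[C@@H](C)C#C
F2 | step 22 | alkynyl C12 aldehyde | CO[C@@H](C=O)[C@@H](C)/C=C(\C)[C@H](OC(N)=O)[C@@H](C)C#C
F3 | step 22 | iodoacrylanilide redox-active ester | COc1cc([C@H](OC)[C@@H](C)CC(=O)ON2C(=O)c3ccccc3C2=O)c(OC)c(NC(=O)/C(C)=C/I)c1
F4 | step 22 | open-chain 12S alcohol | CO[C@@H]([C@@H](O)C[C@H](C)[C@@H](OC)c1cc(OC)cc(NC(=O)/C(C)=C/I)c1OC)[C@@H](C)/C=C(\C)[C@H](OC(N)=O)[C@@H](C)C#C
F5 | step 22 | macrocyclic enyne | CO[C@@H]1[C@@H](C)/C=C(\C)[C@H](OC(N)=O)[C@@H](C)C#C/C=C(\C)C(=O)Nc2cc(OC)cc(c2OC)[C@H](OC)[C@@H](C)C[C@@H]1O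
F6 | step 15 | syn aldol imide | CO[C@@H](CO[Si](C)(C)C(C)(C)C)[C@@H](C)/C=C(\C)[C@H](O)[C@@H](C)C(=O)N1[C@H](Cc2ccccc2)COC1=O
F7 | step 15 | Weinreb amide | CO[C@@H](CO[Si](C)(C)C(C)(C)C)[C@@H](C)/C=C(\C)[C@H](O)[C@@H](C)C(=O)N(C)OC
F8 | step 15 | O7 triethylsilyl ether | CO[C@@H](CO[Si](C)(C)C(C)(C)C)[C@@H](C)/C=C(\C)[C@H](O[Si](CC)(CC)CC)[C@@H](C)C(=O)N(C)OC
F9 | step 15 | C5 aldehyde | CO[C@@H](CO[Si](C)(C)C(C)(C)C)[C@@H](C)/C=C(\C)[C@H](O[Si](CC)(CC)CC)[C@@H](C)C=O
F10 | step 15 | silylated alkyne | CO[C@@H](CO[Si](C)(C)C(C)(C)C)[C@@H](C)/C=C(\C)[C@H](O[Si](CC)(CC)CC)[C@@H](C)C#C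
F11 | step 18 | (Z)-alkenyl pinacolboronate | CO[C@@H](CO[Si](C)(C)C(C)(C)C)[C@@H](C)/C=C(\C)[C@H](OC(N)=O)[C@@H](C)/C=C\B1OC(C)(C)C(C)(C)O1
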